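A direct plan would close rings A and B and the lactone bridge in one intramolecular Diels–Alder reaction of the 3-alkyl-5-bromo-2-pyrone A1 (side chain with the C4 quaternary carbon and an E enol ether). It would then grow ring C on the bromide of adduct A2 by lithiation, addition to a cyclobutenone and thermal ring expansion to methoxyquinone A3, and end with BBr3.
Its weakest steps would be:
- the pyrone cycloaddition, because the diene face would be chosen only by CH3 against CH2OSiR3 on the remote C4 centre, so C5, C6, C7 and C10 would form with poor control and the wrong adduct would have to be separated;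
- the run-up to A1, six linear steps spent on one acyclic quaternary carbon and an enol ether that needs E/Z separation;
- the end game, where a vinyl-lithium would be made beside the bridged lactone and BBr3 would have to cleave three ethers on the finished hydroxyquinone lactone.

Retrosynthetic overview (abietane atom numbers throughout)
The 2-oxabicyclo[2.2.2]octene of the target (bridgeheads C7 and C10; bridges O–C20, C5–C6, C8=C9) contains an isochroman-3-one: ring C fused to the lactone ring C7–O–C20–C10–C9–C8.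
Key disconnection: C5–C10, with the C7–O bond opened for a time. A boat Ireland–Claisen ring contraction of the 1-alkenyl-4-allyl-isochromanone 13 closes ring B, creates C10 and C5 together by chirality transfer from C7, and leaves the lactone oxygen on C20 beside a C6=C7 styrene.
α-Epoxidation and anti opening by the C20 acid return that oxygen to C7 and set C6 and C7; ring A closes last at C2–C3 by metathesis; the arene is oxidised to the hydroxyquinone at the end.
Ring order: C (bought), lactone ring, B (key step), lactone bridge, A.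
C4 enters as a separate enantiopure enyne, so no ring closure depends on CH3 against CH2OR; ring C is never built on the bicycle, and no Lewis-acid ether cleavage is needed.

Key step: step 9

Assumption: benzyl chloride 6 (an intermediate of tapinarof manufacture) and enynol 1 are taken as purchasable; 6 is otherwise one step (SOCl2) from the corresponding benzyl alcohol.

Step 1
Reactants: 1 (E)-3-methylpent-2-en-4-yn-1-ol
Product: 2 [(2S,3S)-3-ethynyl-3-methyloxiran-2-yl]methanol
Conditions: Ti(OiPr)4 (10 mol%), L-(+)-diethyl tartrate (12 mol%), t-BuOOH, 4 Å MS, CH2Cl2, −20 °C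
Reagents that add atoms: tert-butyl hydroperoxide CC(C)(C)OO
Why: Sharpless asymmetric epoxidation touches only the alkene of the allylic alcohol (the alkyne is inert), and for this geraniol-type E-trisubstituted substrate the L-(+)-tartrate catalyst should give the (2S,3S)-epoxide, which fixes the absolute configuration of C4.

Step 2
Reactants: 2 [(2S,3S)-3-ethynyl-3-methyloxiran-2-yl]methanol
Product: 3 tert-butyl{[(2S,3S)-3-ethynyl-3-methyloxiran-2-yl]methoxy}dimethylsilane
Conditions: TBSCl, imidazole, DMF, 0 °C → rt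
Reagents that add atoms: tert-butyldimethylsilyl chloride CC(C)(C)[Si](C)(C)Cl
Why: Standard silylation of the primary alcohol gives the epoxy silyl ether that the next rearrangement needs and leaves both stereocentres untouched.

Step 3
Reactants: 3 tert-butyl{[(2S,3S)-3-ethynyl-3-methyloxiran-2-yl]methoxy}dimethylsilane
Product: 4 (S)-2-{[(tert-butyldimethylsilyl)oxy]methyl}-2-methylbut-3-ynal
Conditions: MeAl(OAr)2 (MABR, Ar = 4-bromo-2,6-di-tert-butylphenyl; 20 mol%), CH2Cl2, −78 → −40 °C
Reagents that add atoms: none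
Why: In this Lewis-acid semipinacol rearrangement of an epoxy silyl ether the tertiary propargylic C–O bond ionises on the bulky aluminium reagent and the siloxymethyl group migrates anti to the leaving oxygen, so the epoxide configuration is passed with inversion to the quaternary carbon (future C4, with CH3 = C18, CH2OSi = C19, CHO = C3, ethynyl = C5).

Step 4
Reactants: 4 (S)-2-{[(tert-butyldimethylsilyl)oxy]methyl}-2-methylbut-3-ynal
Product: 5 (S)-3-{[(tert-butyldimethylsilyl)oxy]methyl}-3-methylpent-1-en-4-yne
Conditions: Ph3PCH3Br, KN(SiMe3)2, THF, 0 °C; then 4, 0 °C → rt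
Reagents that add atoms: methyltriphenylphosphonium bromide C[P+](c1ccccc1)(c1ccccc1)c1ccccc1.[Br-]
Why: Wittig methylenation of the non-enolisable neopentyl aldehyde gives the vinyl group (C3) without touching the quaternary centre or the less acidic alkyne C–H.

Step 5
Reactants: 6 5-(chloromethyl)-2-isopropyl-1,3-dimethoxybenzene
Product: 7 methyl 2-(4-isopropyl-3,5-dimethoxyphenyl)acetate
Conditions: CO (1 atm), MeOH, PdCl2(PPh3)2 (2 mol%), i-Pr2NEt, 60 °C
Reagents that add atoms: carbon monoxide [C-]#[O+]; methanol CO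
Why: Palladium-catalysed methoxycarbonylation (oxidative addition of the benzylic chloride to zerovalent palladium, CO insertion, methanolysis) puts C20 on C10 in one step.

Step 6
Reactants: 7 methyl 2-(4-isopropyl-3,5-dimethoxyphenyl)acetate
Product: 8 methyl 2-(4-isopropyl-3,5-dimethoxyphenyl)pent-4-enoate (racemic)
Conditions: LiN(i-Pr)2, THF, −78 °C; allyl bromide, −78 → 0 °C
Reagents that add atoms: allyl bromide C=CCBr
Why: Alkylation of the arylacetate enolate attaches C1 and C2 to C10, and the new centre may be racemic because it becomes sp2 again in step 9.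

Step 7
Reactants: 8 methyl 2-(4-isopropyl-3,5-dimethoxyphenyl)pent-4-enoate
Product: 9 methyl 2-(2-formyl-4-isopropyl-3,5-dimethoxyphenyl)pent-4-enoate (racemic)
Conditions: POCl3, DMF, 70 °C; then H2O
Reagents that add atoms: N,N-dimethylformamide CN(C)C=O; water O
Why: Vilsmeier–Haack formylation goes to the only free ring positions, each ortho to one methoxy group and para to the other and equivalent by symmetry, so C7 is attached to C8 as one regioisomer.

Step 8
Reactants: 5 (S)-3-{[(tert-butyldimethylsilyl)oxy]methyl}-3-methylpent-1-en-4-yne; 9 methyl 2-(2-formyl-4-isopropyl-3,5-dimethoxyphenyl)pent-4-enoate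
Product: 13 (1S)-4-allyl-1-[(1E,3S)-3-{[(tert-butyldimethylsilyl)oxy]methyl}-3-methylpenta-1,4-dien-1-yl]-7-isopropyl-6,8-dimethoxyisochroman-3-one (C4 epimers of the lactone ring), via alkenylzirconocene chloride 10 (not isolated), via alkenyl(methyl)zinc 11 (not isolated), via zinc alkoxide 12 (not isolated)
Conditions: Cp2Zr(H)Cl, CH2Cl2, rt; Me2Zn, PhMe, −65 °C; (−)-3-exo-morpholinoisoborneol [(−)-MIB, 10 mol%], 9, −30 → 0 °C; then rt; pH 7 buffer; Et3N-washed SiO2
Reagents that add atoms: none
Why: Hydrozirconation of the alkyne (syn, far faster than at the hindered vinyl group), transmetalation to zinc and amino-alcohol-catalysed alkenylzinc addition give the E-allylic alkoxide, which by analogy with benzaldehyde should be (S) with (−)-MIB (the antipodal ligand is taken if the sense is opposite), and the alkoxide then closes the six-membered lactone on the neighbouring methyl ester under non-acidic conditions that do not ionise C7.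

Step 9
Reactants: 13 (1S)-4-allyl-1-[(1E,3S)-3-{[(tert-butyldimethylsilyl)oxy]methyl}-3-methylpenta-1,4-dien-1-yl]-7-isopropyl-6,8-dimethoxyisochroman-3-one
Product: 16 (1R,2S)-1-allyl-2-[(2S)-1-{[tert-butyl(dimethyl)silyl]oxy}-2-methylbut-3-en-2-yl]-6-isopropyl-5,7-dimethoxy-1,2-dihydronaphthalene-1-carboxylic acid, via silyl ketene acetal 14 (not isolated), via trimethylsilyl ester 15 (not isolated)
Conditions: LiN(i-Pr)2, Me3SiCl–Et3N (internal quench), THF, −78 °C; then PhMe, 20 → 70 °C; aq. citric acid (pH 4), 0 °C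
Reagents that add atoms: none
Why: Deprotonation of the benzylic C10–H and O-silylation give the cyclic silyl ketene acetal 14, whose 1,5-diene C10=C20–O–C7–C6=C5 undergoes an Ireland–Claisen rearrangement in which C7–O breaks, C5–C10 forms and the lactone oxygen stays on C20 as silyl ester 15. The closest known reactions are the Claisen ring contraction of lactone silyl ketene acetals that carry an alkenyl group on the carbinol carbon (6-alkenyl-δ-valerolactones to cyclohexenecarboxylic acids) and the thermal rearrangement of 2-alkenyl-dihydropyrans to cyclohexenes. Ring B is the only ring closed, a six-membered carbocycle formed by the [3,3] shift through a boat, because C7 and C10 stay tied by the arene carbons C8 and C9 (a bicyclo[2.2.2]-like array with the shape of the target's lactone core), which excludes a chair. C10 and C5 are created together: the attacked face of C10 is fixed by the configuration of C7 (the alkenyl group must stand pseudo-axial, suprafacial transfer of chirality), the ketene acetal geometry is fixed by the ring, and the E geometry of C5=C6 places the C4 substituent on the side of the carboxyl group and H-5 on the arene side, which is the 5α-H/10β-carboxyl relationship of the target. The selectivity needed is the concerted shift over heterolysis of the donor-activated benzylic C7–O bond and over ketene formation from the enolate; the internal silyl quench at −78 °C, a non-polar solvent for the shift and the poor leaving-group ability of a ketene acetal should secure it, and C4 is only a spectator.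

Step 10
Reactants: 16 (1R,2S)-1-allyl-2-[(2S)-1-{[tert-butyl(dimethyl)silyl]oxy}-2-methylbut-3-en-2-yl]-6-isopropyl-5,7-dimethoxy-1,2-dihydronaphthalene-1-carboxylic acid
Product: 19 bridged hydroxy lactone with free C19–OH: 6α-hydroxy-20,7β-lactone carrying allyl on C10 and the (S)-1-hydroxy-2-methylbut-3-en-2-yl group on C5, via epoxy acid 17 (not isolated), via silyl lactone 18 (not isolated)
Conditions: dimethyldioxirane (acetone), CH2Cl2, −40 → 0 °C; then HF·pyridine, THF, 0 °C → rt
Reagents that add atoms: dimethyldioxirane CC1(C)OO1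
Why: Epoxidation of the electron-rich styrene (far more reactive than the two monosubstituted alkenes) should occur anti to the bulky C5 substituent, that is from the α face, and the C20 acid then opens the oxirane at the benzylic C7 (para and ortho methoxy donors) from the β face with inversion, which gives the 20,7β-olide and the 6α-hydroxyl in one event before HF·pyridine removes the silyl group.

Step 11
Reactants: 19 bridged hydroxy lactone with free C19–OH
Product: 21 6α,19-dihydroxy-12,14-dimethoxyabieta-8,11,13-trien-20,7β-olide, via cyclohexene 20 (not isolated)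
Conditions: RuCl2(=CHPh)(PCy3)(H2IMes) (second-generation Grubbs catalyst, 5 mol%), PhMe, 60 °C; then H2 (5 bar), 70 °C
Reagents that add atoms: none
Why: Ring-closing metathesis of the C10 allyl and C4 vinyl groups closes ring A at C2=C3 without creating a stereocentre, and the ruthenium hydride formed from the same catalyst under hydrogen saturates the new alkene without hydrogenolysis of the benzylic lactone.

Step 12
Reactants: 21 6α,19-dihydroxy-12,14-dimethoxyabieta-8,11,13-trien-20,7β-olide
Product: 22 6α,19-dihydroxy-12-methoxy-11,14-dioxoabieta-8,12-dien-20,7β-olide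
Conditions: (NH4)2Ce(NO3)6, MeCN–H2O (2:1), 0 °C
Reagents that add atoms: water O
Why: Oxidative demethylation by tetravalent cerium (arene radical cation, water attack at the free C11 and at the para C14–OMe, as in the oxidation of 3,4,5-trimethoxytoluene to its quinone) gives the methoxyquinone, the C7–H and the isopropyl C–H lie in the arene plane and resist benzylic oxidation, and the ortho-quinone regioisomer would converge on the same product in step 13.

Step 13
Reactants: 22 6α,19-dihydroxy-12-methoxy-11,14-dioxoabieta-8,12-dien-20,7β-olide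
Product: 23 6α,12,19-trihydroxy-11,14-dioxoabieta-8,12-dien-20,7β-olide (CNP0339604.1)
Conditions: LiOH (0.2 M aq.), THF, 0 °C, 10 min; then 1 M HCl
Reagents that add atoms: lithium hydroxide [Li+].[OH-]
Why: Addition–elimination hydrolysis of the vinylogous methyl ester of the quinone is much faster than saponification of the hindered bridged lactone on the quaternary C10, and acidification releases the hydroxyquinone without touching a stereocentre.

Compound list
1 | (E)-3-methylpent-2-en-4-yn-1-ol | C#C/C(C)=C/CO | starting material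
2 | [(2S,3S)-3-ethynyl-3-methyloxiran-2-yl]methanol | C#C[C@]1(C)O[C@H]1CO | intermediate
3 | tert-butyl{[(2S,3S)-3-ethynyl-3-methyloxiran-2-yl]methoxy}dimethylsilane | C#C[C@]1(C)O[C@H]1CO[Si](C)(C)C(C)(C)C | intermediate
4 | (S)-2-{[(tert-butyldimethylsilyl)oxy]methyl}-2-methylbut-3-ynal | O=C[C@](C)(CO[Si](C)(C)C(C)(C)C)C#C | intermediate
5 | (S)-3-{[(tert-butyldimethylsilyl)oxy]methyl}-3-methylpent-1-en-4-yne | C#C[C@@](C)(CO[Si](C)(C)C(C)(C)C)C=C | intermediate
6 | 5-(chloromethyl)-2-isopropyl-1,3-dimethoxybenzene | ClCc1cc(OC)c(C(C)C)c(OC)c1 | starting material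
7 | methyl 2-(4-isopropyl-3,5-dimethoxyphenyl)acetate | COC(=O)Cc1cc(OC)c(C(C)C)c(OC)c1 | intermediate
8 | methyl 2-(4-isopropyl-3,5-dimethoxyphenyl)pent-4-enoate (racemic) | COC(=O)C(CC=C)c1cc(OC)c(C(C)C)c(OC)c1 | intermediate
9 | methyl 2-(2-formyl-4-isopropyl-3,5-dimethoxyphenyl)pent-4-enoate (racemic) | COC(=O)C(CC=C)c1cc(OC)c(C(C)C)c(OC)c1C=O | intermediate
10 | chlorobis(cyclopentadienyl)[(1E,3S)-3-{[(tert-butyldimethylsilyl)oxy]methyl}-3-methylpenta-1,4-dien-1-yl]zirconium | Cl[Zr](C1C=CC=C1)(C1C=CC=C1)/C=C/[C@@](C)(CO[Si](C)(C)C(C)(C)C)C=C | intermediate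
11 | methyl[(1E,3S)-3-{[(tert-butyldimethylsilyl)oxy]methyl}-3-methylpenta-1,4-dien-1-yl]zinc | C[Zn]/C=C/[C@@](C)(CO[Si](C)(C)C(C)(C)C)C=C | intermediate
12 | methylzinc alkoxide of methyl 2-{2-[(1S,2E,4S)-4-{[(tert-butyldimethylsilyl)oxy]methyl}-1-hydroxy-4-methylhexa-2,5-dien-1-yl]-4-isopropyl-3,5-dimethoxyphenyl}pent-4-enoate | COC(=O)C(CC=C)c1cc(OC)c(C(C)C)c(OC)c1[C@@H](O[Zn]C)/C=C/[C@@](C)(CO[Si](C)(C)C(C)(C)C)C=C | intermediate
13 | (1S)-4-allyl-1-[(1E,3S)-3-{[(tert-butyldimethylsilyl)oxy]methyl}-3-methylpenta-1,4-dien-1-yl]-7-isopropyl-6,8-dimethoxyisochroman-3-one (C4 epimers) | CC(C)c1c(OC)cc2c(c1OC)[C@@H](OC(=O)C2CC=C)/C=C/[C@@](C)(CO[Si](C)(C)C(C)(C)C)C=C | intermediate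
14 | (1S)-4-allyl-1-[(1E,3S)-3-{[(tert-butyldimethylsilyl)oxy]methyl}-3-methylpenta-1,4-dien-1-yl]-7-isopropyl-6,8-dimethoxy-3-[(trimethylsilyl)oxy]-1H-isochromene | CC(C)c1c(OC)cc2c(c1OC)[C@@H](OC(O[Si](C)(C)C)=C2CC=C)/C=C/[C@@](C)(CO[Si](C)(C)C(C)(C)C)C=C | intermediate
15 | trimethylsilyl ester of acid 16 | CC(C)c1c(OC)cc2c(c1OC)C=C[C@@H]([C@@](C)(CO[Si](C)(C)C(C)(C)C)C=C)[C@@]2(CC=C)C(=O)O[Si](C)(C)C | intermediate
16 | (1R,2S)-1-allyl-2-[(2S)-1-{[tert-butyl(dimethyl)silyl]oxy}-2-methylbut-3-en-2-yl]-6-isopropyl-5,7-dimethoxy-1,2-dihydronaphthalene-1-carboxylic acid | CC(C)c1c(OC)cc2c(c1OC)C=C[C@@H]([C@@](C)(CO[Si](C)(C)C(C)(C)C)C=C)[C@@]2(CC=C)C(=O)O | intermediate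
17 | 6α,7α-epoxide of 16 (oxirane on the ring alkene, anti to the C5 side chain and to the carboxyl group) | CC(C)c1c(OC)cc2c(c1OC)[C@@H]1O[C@@H]1[C@@H]([C@@](C)(CO[Si](C)(C)C(C)(C)C)C=C)[C@@]2(CC=C)C(=O)O | intermediate
18 | bridged lactone from 17: C20 carboxyl oxygen bonded to C7 on the β face, OH on C6 α, C10 allyl, C5 side chain as silyl ether | CC(C)c1c(OC)cc2c(c1OC)[C@H]1OC(=O)[C@]2(CC=C)[C@@H]([C@H]1O)[C@@](C)(CO[Si](C)(C)C(C)(C)C)C=C | intermediate
19 | bridged hydroxy lactone as 18 with free C19–OH (6α-hydroxy-20,7β-lactone, C10 allyl, C5 (S)-1-hydroxy-2-methylbut-3-en-2-yl) | CC(C)c1c(OC)cc2c(c1OC)[C@H]1OC(=O)[C@]2(CC=C)[C@@H]([C@H]1O)[C@@](C)(CO)C=C | intermediate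
20 | 6α,19-dihydroxy-12,14-dimethoxyabieta-2,8,11,13-tetraen-20,7β-olide | CC(C)c1c(OC)cc2c(c1OC)[C@H]1OC(=O)[C@@]23CC=C[C@](C)(CO)[C@@H]3[C@H]1O | intermediate
21 | 6α,19-dihydroxy-12,14-dimethoxyabieta-8,11,13-trien-20,7β-olide | CC(C)c1c(OC)cc2c(c1OC)[C@H]1OC(=O)[C@@]23CCC[C@](C)(CO)[C@@H]3[C@H]1O | intermediate
22 | 6α,19-dihydroxy-12-methoxy-11,14-dioxoabieta-8,12-dien-20,7β-olide | CC(C)C1=C(OC)C(=O)C2=C(C1=O)[C@H]1OC(=O)[C@@]23CCC[C@](C)(CO)[C@@H]3[C@H]1O | intermediate
23 | 6α,12,19-trihydroxy-11,14-dioxoabieta-8,12-dien-20,7β-olide, (4S,5S,6R,7R,10R) (CNP0339604.1) | CC(C)C1=C(O)C(=O)C2=C(C1=O)[C@H]1OC(=O)[C@@]23CCC[C@](C)(CO)[C@@H]3[C@H]1O | target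

Total step count: 13. Longest linear sequence: 10 steps (steps 1–4 and 8–13).

Steps most likely to fail

Step 9. The shift may be too slow, because in the boat the allyl group on C10 and the quaternary C4 group on C5 are eclipsed across the forming bond. Heterolysis of the activated C7–O bond (loss of the C7 information) or ketene formation from the enolate may then take over. Fallback: C10 is made quaternary after ring B, by alkylation and not by the shift. Setting out from 7, Vilsmeier formylation would give methyl 2-(2-formyl-4-isopropyl-3,5-dimethoxyphenyl)acetate F1. The conditions of step 8 (with 5) would give the 4-unsubstituted isochromanone F2. Its Ireland–Claisen shift has only hydrogen in the eclipsed position and should give the tertiary acid F3 (C10 epimers). Double deprotonation (LiN(i-Pr)2, 2.2 equiv, THF, −78 °C) and allyl bromide should then alkylate the planar dianion anti to the bulky C5 substituent and come back to the route at 16.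

Step 12. The arene has no para-dioxygen pattern, so the oxidation may stall at the radical cation, nitrate the ring or attack side-chain positions. Fallback: the C11 oxygen is put in first and the oxidation is then that of a p-methoxyphenol. Setting out from 21, NBS (MeCN, 0 °C) would brominate the only free ring position to the 11-bromide F4. Borylation (B2pin2, PdCl2(dppf), KOAc, dioxane, 80 °C) would give the 11-boronate F5, and NaBO3 (THF–H2O) the 11-phenol F6. PhI(OAc)2 in aqueous MeCN at 0 °C should then oxidise F6 with loss of the C14 methyl group and come back to the route at 22.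

Step 8. Face selection in the alkenylzinc addition to the doubly ortho-substituted aldehyde may be poor. Fallback: C7 is set by reduction and not by addition. Setting out from 5 and 9, zirconocene 10 with ZnBr2 (cat.) would add without control, and a cold neutral quench would give the hydroxy ester F7 (C7 epimers). Dess–Martin periodinane would give the aryl dienone F8. Corey–Bakshi–Shibata reduction (2-methyl-CBS-oxazaborolidine of the appropriate hand, catecholborane, PhMe, −78 °C; the di-ortho-substituted aryl ring as the large group) should give the (S)-hydroxy ester F9. DBU (PhMe, rt) would close F9 to the lactone and come back to the route at 13.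

Further compounds
F1 | step 9 | methyl 2-(2-formyl-4-isopropyl-3,5-dimethoxyphenyl)acetate | COC(=O)Cc1cc(OC)c(C(C)C)c(OC)c1C=O
F2 | step 9 | (1S)-1-[(1E,3S)-3-{[(tert-butyldimethylsilyl)oxy]methyl}-3-methylpenta-1,4-dien-1-yl]-7-isopropyl-6,8-dimethoxyisochroman-3-one | CC(C)c1c(OC)cc2c(c1OC)[C@@H](OC(=O)C2)/C=C/[C@@](C)(CO[Si](C)(C)C(C)(C)C)C=C
F3 | step 9 | acid 16 without the allyl group (C10–H, C10 epimers) | CC(C)c1c(OC)cc2c(c1OC)C=C[C@@H]([C@@](C)(CO[Si](C)(C)C(C)(C)C)C=C)C2C(=O)O
F4 | step 12 | 11-bromo-6α,19-dihydroxy-12,14-dimethoxyabieta-8,11,13-trien-20,7β-olide | CC(C)c1c(OC)c(Br)c2c(c1OC)[C@H]1OC(=O)[C@@]23CCC[C@](C)(CO)[C@@H]3[C@H]1O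
F5 | step 12 | 11-(4,4,5,5-tetramethyl-1,3,2-dioxaborolan-2-yl)-6α,19-dihydroxy-12,14-dimethoxyabieta-8,11,13-trien-20,7β-olide | CC(C)c1c(OC)c(B4OC(C)(C)C(C)(C)O4)c2c(c1OC)[C@H]1OC(=O)[C@@]23CCC[C@](C)(CO)[C@@H]3[C@H]1O
F6 | step 12 | 6α,11,19-trihydroxy-12,14-dimethoxyabieta-8,11,13-trien-20,7β-olide | CC(C)c1c(OC)c(O)c2c(c1OC)[C@H]1OC(=O)[C@@]23CCC[C@](C)(CO)[C@@H]3[C@H]1O
F7 | step 8 | methyl 2-{2-[(2E,4S)-4-{[(tert-butyldimethylsilyl)oxy]methyl}-1-hydroxy-4-methylhexa-2,5-dien-1-yl]-4-isopropyl-3,5-dimethoxyphenyl}pent-4-enoate (carbinol epimers) | COC(=O)C(CC=C)c1cc(OC)c(C(C)C)c(OC)c1C(O)/C=C/[C@@](C)(CO[Si](C)(C)C(C)(C)C)C=C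
F8 | step 8 | methyl 2-{2-[(2E,4S)-4-{[(tert-butyldimethylsilyl)oxy]methyl}-4-methylhexa-2,5-dienoyl]-4-isopropyl-3,5-dimethoxyphenyl}pent-4-enoate | COC(=O)C(CC=C)c1cc(OC)c(C(C)C)c(OC)c1C(=O)/C=C/[C@@](C)(CO[Si](C)(C)C(C)(C)C)C=C
F9 | step 8 | methyl 2-{2-[(1S,2E,4S)-4-{[(tert-butyldimethylsilyl)oxy]methyl}-1-hydroxy-4-methylhexa-2,5-dien-1-yl]-4-isopropyl-3,5-dimethoxyphenyl}pent-4-enoate | COC(=O)C(CC=C)c1cc(OC)c(C(C)C)c(OC)c1[C@@H](O)/C=C/[C@@](C)(CO[Si](C)(C)C(C)(C)C)C=C
A1 | direct plan | 5-bromo-3-[(4S,5E)-4-{[(tert-butyldimethylsilyl)oxy]methyl}-6-methoxy-4-methylhex-5-en-1-yl]-2H-pyran-2-one | O=C1OC=C(Br)C=C1CCC[C@](C)(CO[Si](C)(C)C(C)(C)C)/C=C/OC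
A2 | direct plan | 8-bromo-6α-methoxy-19-[(tert-butyldimethylsilyl)oxy]-11,12,13,14,15,16,17-heptanorabiet-8-en-20,7β-olide | C2=C(Br)[C@H]1OC(=O)[C@@]23CCC[C@](C)(CO[Si](C)(C)C(C)(C)C)[C@@H]3[C@H]1OC
A3 | direct plan | 6α,12-dimethoxy-19-[(tert-butyldimethylsilyl)oxy]-11,14-dioxoabieta-8,12-dien-20,7β-olide | CC(C)C1=C(OC)C(=O)C2=C(C1=O)[C@H]1OC(=O)[C@@]23CCC[C@](C)(CO[Si](C)(C)C(C)(C)C)[C@@H]3[C@H]1OC
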